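**Assumption:** Agehoustin C has no stereocentre and no configurationally stable axis, so "single enantiomer" is met trivially; the target is built exactly as in the given SMILES. Compounds 1, 6 and 7 are taken as commercial.

**Retrosynthetic overview**
1. The pyranone (C) ring is formed last, in one step, from three components: iodophenol 5 + CO + aryl alkyne 12 (Pd carbonylative Sonogashira coupling/annulation). C4 comes from CO, so no acetophenone, chalcone or diketone is used.
2. A-ring partner 5: 1,2,3,4-tetramethoxybenzene → ortho-lithiation/borylation/oxidation → ortho-iodination.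
3. B-ring partner 12: 1-bromo-2,4,5-trimethoxybenzene → Sonogashira with TIPS-acetylene → lithiation between the two flanking OMe groups/oxidation (sets the 3'-OH) → desilylation.
4. Both aromatic rings are bought intact; neither phenol is protected.

**Route**

Step 1
Reactants: 1 1,2,3,4-tetramethoxybenzene
Product: 4 2,3,4,5-tetramethoxyphenol, via aryllithium 2 (not isolated), via arylboronate 3 (not isolated)
Conditions: n-BuLi (1.2 equiv), TMEDA, THF, 0 °C → rt; B(OMe)3, −78 °C → rt; AcOH, 30% H2O2, 0 °C → rt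
Reagents that add atoms: hydrogen peroxide, OO
Why: Directed ortho-metalation followed by borylation and oxidative B→O 1,2-aryl shift; the symmetric arene has only one kind of C–H (ortho to OMe), so a single phenol forms.

Step 2
Reactants: 4 2,3,4,5-tetramethoxyphenol
Product: 5 2-iodo-3,4,5,6-tetramethoxyphenol
Conditions: NIS (1.05 equiv), MeCN, 0 °C, dark
Reagents that add atoms: N-iodosuccinimide, O=C1CCC(=O)N1I
Why: Electrophilic aromatic iodination at the only free ring position, which is ortho to the free OH and strongly activated, so it should outrun oxidation to the quinone at 0 °C.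

Step 3
Reactants: 6 1-bromo-2,4,5-trimethoxybenzene; 7 ethynyltriisopropylsilane (TIPS-acetylene)
Product: 8 triisopropyl[(2,4,5-trimethoxyphenyl)ethynyl]silane
Conditions: PdCl2(MeCN)2 (2 mol %), XPhos (6 mol %), Cs2CO3, MeCN, 80 °C
Reagents that add atoms: none
Why: Copper-free Sonogashira coupling; the bulky electron-rich phosphine allows oxidative addition into the electron-rich ortho-methoxy aryl bromide, and TIPS gives an alkyne robust enough for step 4.

Step 4
Reactants: 8 triisopropyl[(2,4,5-trimethoxyphenyl)ethynyl]silane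
Product: 11 2,3,6-trimethoxy-5-[(triisopropylsilyl)ethynyl]phenol, via aryllithium 9 (not isolated), via arylboronate 10 (not isolated)
Conditions: n-BuLi (1.3 equiv), THF, −20 → 0 °C; B(OMe)3, −78 °C → rt; AcOH, 30% H2O2, 0 °C → rt
Reagents that add atoms: hydrogen peroxide, OO
Why: Directed ortho-metalation then borylation–oxidation; C3–H lies between two OMe groups (the doubly chelated, most acidic site) whereas C6–H has only one OMe, and the hindered TIPS-alkyne should resist attack at silicon and carbolithiation at ≤0 °C.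

Step 5
Reactants: 11 2,3,6-trimethoxy-5-[(triisopropylsilyl)ethynyl]phenol
Product: 12 5-ethynyl-2,3,6-trimethoxyphenol
Conditions: TBAF (2.2 equiv), THF, 0 °C → rt; aq. NH4Cl
Reagents that add atoms: none
Why: Fluoride-mediated protodesilylation of the C(sp)–Si bond; the aryl methyl ethers and the phenol (as phenoxide) are inert.

Step 6
Reactants: 5 2-iodo-3,4,5,6-tetramethoxyphenol; 12 5-ethynyl-2,3,6-trimethoxyphenol (1.3 equiv)
Product: 15 Agehoustin C [2-(3-hydroxy-2,4,5-trimethoxyphenyl)-5,6,7,8-tetramethoxy-4H-chromen-4-one], via ynone 13 (not isolated), via enaminone 14 (not isolated)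
Conditions: PdCl2(dppf) (5 mol %), CO (10–20 atm), Et2NH, 110–120 °C, autoclave
Reagents that add atoms: carbon monoxide, [C-]#[O+]
Why: Pd-catalysed carbonylative Sonogashira coupling/annulation: oxidative addition of Ar–I, CO insertion and alkynylation give ynone 13, Et2NH adds (aza-Michael) to give enaminone 14, and the ortho-phenol closes the six-membered ring by addition–elimination with loss of Et2NH, which favours flavone over aurone; the 3'-OH is flanked by two OMe groups and is a poor nucleophile for the aroyl–Pd species; no stereocentre is formed.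

**Compound list**
1 | 1,2,3,4-tetramethoxybenzene | COc1ccc(OC)c(OC)c1OC | starting material
2 | (2,3,4,5-tetramethoxyphenyl)lithium | [Li]c1cc(OC)c(OC)c(OC)c1OC | intermediate
3 | dimethyl (2,3,4,5-tetramethoxyphenyl)boronate | COB(OC)c1cc(OC)c(OC)c(OC)c1OC | intermediate
4 | 2,3,4,5-tetramethoxyphenol | COc1cc(O)c(OC)c(OC)c1OC | intermediate
5 | 2-iodo-3,4,5,6-tetramethoxyphenol | COc1c(O)c(I)c(OC)c(OC)c1OC | intermediate
6 | 1-bromo-2,4,5-trimethoxybenzene | COc1cc(OC)c(Br)cc1OC | starting material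
7 | ethynyltriisopropylsilane | C#C[Si](C(C)C)(C(C)C)C(C)C | starting material
8 | triisopropyl[(2,4,5-trimethoxyphenyl)ethynyl]silane | COc1cc(OC)c(C#C[Si](C(C)C)(C(C)C)C(C)C)cc1OC | intermediate
9 | {2,3,6-trimethoxy-5-[(triisopropylsilyl)ethynyl]phenyl}lithium | COc1cc(C#C[Si](C(C)C)(C(C)C)C(C)C)c(OC)c([Li])c1OC | intermediate
10 | dimethyl {2,3,6-trimethoxy-5-[(triisopropylsilyl)ethynyl]phenyl}boronate | COB(OC)c1c(OC)c(OC)cc(C#C[Si](C(C)C)(C(C)C)C(C)C)c1OC | intermediate
11 | 2,3,6-trimethoxy-5-[(triisopropylsilyl)ethynyl]phenol | COc1cc(C#C[Si](C(C)C)(C(C)C)C(C)C)c(OC)c(O)c1OC | intermediate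
12 | 5-ethynyl-2,3,6-trimethoxyphenol | C#Cc1cc(OC)c(OC)c(O)c1OC | intermediate
13 | 1-(2-hydroxy-3,4,5,6-tetramethoxyphenyl)-3-(3-hydroxy-2,4,5-trimethoxyphenyl)prop-2-yn-1-one | COc1cc(C#CC(=O)c2c(O)c(OC)c(OC)c(OC)c2OC)c(OC)c(O)c1OC | intermediate
14 | (E)-3-(diethylamino)-1-(2-hydroxy-3,4,5,6-tetramethoxyphenyl)-3-(3-hydroxy-2,4,5-trimethoxyphenyl)prop-2-en-1-one | CCN(CC)/C(=C/C(=O)c1c(O)c(OC)c(OC)c(OC)c1OC)c1cc(OC)c(OC)c(O)c1OC | intermediate
15 | Agehoustin C, 2-(3-hydroxy-2,4,5-trimethoxyphenyl)-5,6,7,8-tetramethoxy-4H-chromen-4-one | COc1cc(-c2cc(=O)c3c(OC)c(OC)c(OC)c(OC)c3o2)c(OC)c(O)c1OC | target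

**Totals**
Total step count: 6 (steps 1–2 and 3–5 are two branches that converge in step 6).
Longest linear sequence: 4 steps (6 → 8 → 11 → 12 → 15).

**Three steps most likely to fail**

Step 6 (key step). The iodide is hindered and very electron-rich, so oxidative addition may be slow; aminocarbonylation to the diethylamide or non-carbonylative coupling to a 2-arylbenzofuran may compete.
The fallback sets out from phenol 4 and alkyne 12 and comes back to the route at ynone 13. Ortho-formylation of 4 (MgCl2, Et3N, paraformaldehyde, MeCN, reflux) gives 2-hydroxy-3,4,5,6-tetramethoxybenzaldehyde F1. Alkyne 12 is converted with n-BuLi (2.1 equiv, THF, −78 °C) into its O,C-dilithio derivative F2, which is added to F1 (pre-deprotonated with NaH) to give racemic 1-(2-hydroxy-3,4,5,6-tetramethoxyphenyl)-3-(3-hydroxy-2,4,5-trimethoxyphenyl)prop-2-yn-1-ol F3. MnO2 (CH2Cl2, rt) oxidises F3 to 13, and Et2NH in EtOH at 50 °C takes 13 through 14 to 15. The carbonyl carbon then comes from formaldehyde and no palladium step is needed.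

Step 4. n-BuLi may add to the alkyne, or some lithiation may occur at C6.
The fallback sets out from bromide 6, reuses 7, and comes back at 11. Br/Li exchange on 6 (n-BuLi, THF, −78 °C) gives (2,4,5-trimethoxyphenyl)lithium F4, which is quenched with TMSCl to trimethyl(2,4,5-trimethoxyphenyl)silane F5. The silyl group is an inert, bulky, non-directing placeholder, so n-BuLi (THF, 0 °C) metalates only between the two OMe groups to give [2,3,6-trimethoxy-5-(trimethylsilyl)phenyl]lithium F6. B(OMe)3 converts F6 into dimethyl [2,3,6-trimethoxy-5-(trimethylsilyl)phenyl]boronate F7, and alkaline H2O2 gives 2,3,6-trimethoxy-5-(trimethylsilyl)phenol F8. Ac2O/pyridine gives 2,3,6-trimethoxy-5-(trimethylsilyl)phenyl acetate F9. ICl (CH2Cl2, −78 → 0 °C) effects ipso-iododesilylation to 5-iodo-2,3,6-trimethoxyphenyl acetate F10. Sonogashira coupling of F10 with 7 (PdCl2(PPh3)2, CuI, Et3N, rt) gives 2,3,6-trimethoxy-5-[(triisopropylsilyl)ethynyl]phenyl acetate F11, and K2CO3/MeOH removes the acetate to give 11.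

Step 2. The pentaoxygenated phenol may be oxidised to a quinone by the iodinating agent.
The fallback sets out from 4 and comes back at 5. MOMCl/i-Pr2NEt (CH2Cl2) gives 1-(methoxymethoxy)-2,3,4,5-tetramethoxybenzene F12. n-BuLi (THF, 0 °C) removes the only ring proton, which sits between OMOM and OMe, to give [2-(methoxymethoxy)-3,4,5,6-tetramethoxyphenyl]lithium F13. Iodine converts F13 into 1-iodo-2-(methoxymethoxy)-3,4,5,6-tetramethoxybenzene F14, and HCl/MeOH at rt removes the MOM group to give 5. Iodine is thus introduced by a nucleophilic aryl–metal route and never meets the free phenol.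

**Further compounds**
F1 | step 6 | 2-hydroxy-3,4,5,6-tetramethoxybenzaldehyde | O=Cc1c(O)c(OC)c(OC)c(OC)c1OC
F2 | step 6 | O,C-dilithio derivative of 12 (lithium 5-(lithioethynyl)-2,3,6-trimethoxyphenolate) | [Li]C#Cc1cc(OC)c(OC)c(O[Li])c1OC
F3 | step 6 | rac-1-(2-hydroxy-3,4,5,6-tetramethoxyphenyl)-3-(3-hydroxy-2,4,5-trimethoxyphenyl)prop-2-yn-1-ol | OC(C#Cc1cc(OC)c(OC)c(O)c1OC)c1c(O)c(OC)c(OC)c(OC)c1OC
F4 | step 4 | (2,4,5-trimethoxyphenyl)lithium | [Li]c1cc(OC)c(OC)cc1OC
F5 | step 4 | trimethyl(2,4,5-trimethoxyphenyl)silane | COc1cc(OC)c([Si](C)(C)C)cc1OC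
F6 | step 4 | [2,3,6-trimethoxy-5-(trimethylsilyl)phenyl]lithium | [Li]c1c(OC)c(OC)cc([Si](C)(C)C)c1OC
F7 | step 4 | dimethyl [2,3,6-trimethoxy-5-(trimethylsilyl)phenyl]boronate | COB(OC)c1c(OC)c(OC)cc([Si](C)(C)C)c1OC
F8 | step 4 | 2,3,6-trimethoxy-5-(trimethylsilyl)phenol | Oc1c(OC)c(OC)cc([Si](C)(C)C)c1OC
F9 | step 4 | 2,3,6-trimethoxy-5-(trimethylsilyl)phenyl acetate | CC(=O)Oc1c(OC)c(OC)cc([Si](C)(C)C)c1OC
F10 | step 4 | 5-iodo-2,3,6-trimethoxyphenyl acetate | CC(=O)Oc1c(OC)c(OC)cc(I)c1OC
F11 | step 4 | 2,3,6-trimethoxy-5-[(triisopropylsilyl)ethynyl]phenyl acetate | CC(=O)Oc1c(OC)c(OC)cc(C#C[Si](C(C)C)(C(C)C)C(C)C)c1OC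
F12 | step 2 | 1-(methoxymethoxy)-2,3,4,5-tetramethoxybenzene | COCOc1cc(OC)c(OC)c(OC)c1OC
F13 | step 2 | [2-(methoxymethoxy)-3,4,5,6-tetramethoxyphenyl]lithium | [Li]c1c(OCOC)c(OC)c(OC)c(OC)c1OC
F14 | step 2 | 1-iodo-2-(methoxymethoxy)-3,4,5,6-tetramethoxybenzene | COCOc1c(I)c(OC)c(OC)c(OC)c1OC
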